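Numbering the quinone ring C1(=O), C2(OMe), C3–H, C4(=O), C5–H, C6(chain), the route rests on the 1,3-dioxygenation C2/C4 across C3–H with the chain on C6, β to C2 through C1: a masked alkylresorcylate, as in polyketide alkylresorcinols. A Michael–Claisen annulation joins an open-chain (E)-enone acid (C3 methyl, C2 carbonyl, C1=C6 alkene, full side chain) with dimethyl malonate: its central carbon becomes C5 and bonds to C6, one ester carbon becomes C4 and is captured by the C3 enolate. The spare ester later differentiates the two oxygens (chelated OH versus OMe) and is then expelled as CO2; para-oxidation of the phenol installs C1=O last.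

Key step: step 3

Remark on the chemistry: 6, 7 and 8 form as racemates (7 and 8 also as diastereomer mixtures). This is harmless, because every stereocentre is erased on aromatisation and the target has none.

Step 1
Reactants: 1 16-hydroxyhexadecanoic acid
Product: 2 16-oxohexadecanoic acid
Conditions: IBX (1.3 equiv), EtOAc, 80 °C
Reagents that add atoms: none
Why: Hypervalent-iodine (IBX) oxidation of a primary alcohol stops at the aldehyde in the absence of water and leaves the carboxylic acid untouched.

Step 2
Reactants: 2 16-oxohexadecanoic acid; 3 1-(triphenyl-λ5-phosphanylidene)propan-2-one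
Product: 4 (16E)-18-oxononadec-16-enoic acid
Conditions: 3 (2.2 equiv), THF, 65 °C
Reagents that add atoms: none
Why: Wittig olefination with a ketone-stabilised ylide should give the (E)-enone selectively; the free acid is tolerated by the weakly basic ylide used in excess, and the acidic product is separated from the phosphine oxide by base extraction.

Step 3
Reactants: 4 (16E)-18-oxononadec-16-enoic acid; 5 dimethyl malonate
Product: 7 15-[3-hydroxy-2-(methoxycarbonyl)-5-oxocyclohex-3-en-1-yl]pentadecanoic acid (enol form of the cyclic β-keto ester), via malonate Michael adduct 6 (not isolated)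
Conditions: NaOMe (3 equiv), MeOH, 65 °C; then aq. HCl, 0 °C
Reagents that add atoms: none
Why: Tandem Michael addition–Claisen (Dieckmann-type) condensation, the classical malonate/enone route to cyclohexane-1,3-diones: sodiomalonate adds in 1,4-fashion to the β-carbon (C16) of enone 4, forming the C5–C6 ring bond and enolate 6. Proton transfer gives the terminal methyl enolate, which attacks one malonate ester in a 6-(enolexo)-exo-trig acyl substitution with loss of methoxide, forming the C3–C4 bond and closing the only ring of the molecule. The equilibria should be pulled forward by the doubly stabilised 1,3-dicarbonyl anion of 7, which drains the retro-Michael path. The selectivities needed are 1,4- over 1,2-addition, secured by the soft stabilised malonate anion, and cyclisation through the methyl rather than the internal CH2 enolate, secured because the latter could only close a four-membered ring; the chain carboxylate is an inert spectator. The two new stereocentres (chain-bearing and ester-bearing ring carbons) are controlled only by the thermodynamic trans preference through the epimerisable ester carbon, which is irrelevant because both are erased on aromatisation.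

Step 4
Reactants: 7 15-[3-hydroxy-2-(methoxycarbonyl)-5-oxocyclohex-3-en-1-yl]pentadecanoic acid
Product: 9 methyl 2-hydroxy-4-methoxy-6-(15-methoxy-15-oxopentadecyl)benzoate, via ring enol ether 8 (not isolated)
Conditions: I2 (1.5 equiv), MeOH, 65 °C; aq. Na2S2O3 work-up
Reagents that add atoms: methanol, CO
Why: Iodine–methanol oxidative aromatisation of a cyclic 1,3-dione ester: HI formed in situ should catalyse enol-ether formation at the unhindered, non-chelated ring carbonyl (8) and Fischer esterification of the chain acid, α-iodination/dehydroiodination then aromatises the ring, and the other oxygen ends as the ester-chelated phenol that resists etherification.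

Step 5
Reactants: 9 methyl 2-hydroxy-4-methoxy-6-(15-methoxy-15-oxopentadecyl)benzoate
Product: 11 15-(3-hydroxy-5-methoxyphenyl)pentadecanoic acid, via salicylic diacid 10 (not isolated)
Conditions: KOH, H2O/DMSO, 100 °C; then HCl to pH 1, 90 °C
Reagents that add atoms: potassium hydroxide, [K+].[OH-]
Why: Saponification of both esters followed by acid-promoted protodecarboxylation of the electron-rich salicylic acid 10 (ipso-protonation ortho to OH and para to OMe) should remove the activating carboxyl group, while the aryl methyl ether is stable to hot alkali.

Step 6
Reactants: 11 15-(3-hydroxy-5-methoxyphenyl)pentadecanoic acid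
Product: 12 15-(5-methoxy-3,6-dioxocyclohexa-1,4-dien-1-yl)pentadecanoic acid
Conditions: (KSO3)2NO (2.5 equiv), KH2PO4 buffer, H2O/acetone, rt
Reagents that add atoms: potassium nitrosodisulfonate (Fremy's salt), [K+].[K+].[O-]S(=O)(=O)N([O])S(=O)(=O)[O-]
Why: Teuber oxidation: the phenoxyl radical formed by the first equivalent of the nitroxide should be trapped by a second equivalent at the free para position (between OMe and the chain), and loss of imidodisulfonate gives the para-quinone, the established outcome for 3-methoxy-5-alkylphenols.

Compound list
1 | 16-hydroxyhexadecanoic acid | OCCCCCCCCCCCCCCCC(=O)O | starting material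
2 | 16-oxohexadecanoic acid | O=CCCCCCCCCCCCCCCC(=O)O | intermediate
3 | 1-(triphenyl-λ5-phosphanylidene)propan-2-one | CC(=O)C=P(c1ccccc1)(c1ccccc1)c1ccccc1 | starting material
4 | (16E)-18-oxononadec-16-enoic acid | CC(=O)/C=C/CCCCCCCCCCCCCCC(=O)O | intermediate
5 | dimethyl malonate | COC(=O)CC(=O)OC | starting material
6 | 16-[bis(methoxycarbonyl)methyl]-18-oxononadecanoic acid (racemic, formed in situ) | CC(=O)CC(CCCCCCCCCCCCCCC(=O)O)C(C(=O)OC)C(=O)OC | intermediate
7 | 15-[3-hydroxy-2-(methoxycarbonyl)-5-oxocyclohex-3-en-1-yl]pentadecanoic acid (racemic, diastereomer mixture) | COC(=O)C1C(CCCCCCCCCCCCCCC(=O)O)CC(=O)C=C1O | intermediate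
8 | methyl 15-[5-methoxy-2-(methoxycarbonyl)-3-oxocyclohex-4-en-1-yl]pentadecanoate (racemic, diastereomer mixture, formed in situ) | COC(=O)C1C(CCCCCCCCCCCCCCC(=O)OC)CC(OC)=CC1=O | intermediate
9 | methyl 2-hydroxy-4-methoxy-6-(15-methoxy-15-oxopentadecyl)benzoate | COC(=O)c1c(O)cc(OC)cc1CCCCCCCCCCCCCCC(=O)OC | intermediate
10 | 2-(14-carboxytetradecyl)-6-hydroxy-4-methoxybenzoic acid (formed in situ) | COc1cc(O)c(C(=O)O)c(CCCCCCCCCCCCCCC(=O)O)c1 | intermediate
11 | 15-(3-hydroxy-5-methoxyphenyl)pentadecanoic acid | COc1cc(O)cc(CCCCCCCCCCCCCCC(=O)O)c1 | intermediate
12 | 15-(5-methoxy-3,6-dioxocyclohexa-1,4-dien-1-yl)pentadecanoic acid | COC1=CC(=O)C=C(CCCCCCCCCCCCCCC(=O)O)C1=O | target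

Total step count: 6. Longest linear sequence: 6 steps (1 to 12).

Steps most likely to fail

Step 5. The hindered, chelated aryl ester may resist saponification, or the protodecarboxylation may stall. The fallback moves the decarboxylation to the stage where it is trivial. It sets out from 7: aq. NaOH at reflux, then HCl at reflux, should saponify the ring ester and decarboxylate the β-keto acid to the symmetric dione 15-(3,5-dioxocyclohexyl)pentadecanoic acid F2. I2 in MeOH at 65 °C then aromatises, mono-etherifies and esterifies it to methyl 15-(3-hydroxy-5-methoxyphenyl)pentadecanoate F3. LiOH in THF/H2O followed by acidification returns to the route at 11.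

Step 4. Etherification may occur at both ring oxygens or stop before aromatisation, and the electron-rich ring may be iodinated. The fallback separates aromatisation from methylation. It sets out from 7: bromination–dehydrobromination (Br2, 1 equiv, DMF, 0 °C to rt) should give the resorcylate 15-[3,5-dihydroxy-2-(methoxycarbonyl)phenyl]pentadecanoic acid F1. MeI (2.2 equiv) and K2CO3 in acetone then methylate the chain acid and the non-chelated para hydroxyl only, returning to the route at 9.

Step 6. Ortho-oxidation and radical over-oxidation may compete, or the lipophilic acid may mix poorly with the aqueous oxidant. The fallback reaches the quinone through a para-aminophenol. It sets out from 11: para-nitrosation (NaNO2, aq. AcOH/EtOH, 0 °C) should give 15-(5-hydroxy-3-methoxy-2-nitrosophenyl)pentadecanoic acid F4. Reduction (Na2S2O4, aq. NaOH) gives 15-(2-amino-5-hydroxy-3-methoxyphenyl)pentadecanoic acid F5. Oxidation with FeCl3 in aq. HCl forms the quinone imine, which hydrolyses in the flask and returns to the route at 12.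

The key step is ranked below these three because it uses a long-proven reaction type.

Further compounds
F1 | step 4 | 15-[3,5-dihydroxy-2-(methoxycarbonyl)phenyl]pentadecanoic acid | COC(=O)c1c(O)cc(O)cc1CCCCCCCCCCCCCCC(=O)O
F2 | step 5 | 15-(3,5-dioxocyclohexyl)pentadecanoic acid | O=C1CC(=O)CC(CCCCCCCCCCCCCCC(=O)O)C1
F3 | step 5 | methyl 15-(3-hydroxy-5-methoxyphenyl)pentadecanoate | COc1cc(O)cc(CCCCCCCCCCCCCCC(=O)OC)c1
F4 | step 6 | 15-(5-hydroxy-3-methoxy-2-nitrosophenyl)pentadecanoic acid | COc1cc(O)cc(CCCCCCCCCCCCCCC(=O)O)c1N=O
F5 | step 6 | 15-(2-amino-5-hydroxy-3-methoxyphenyl)pentadecanoic acid | COc1cc(O)cc(CCCCCCCCCCCCCCC(=O)O)c1N
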